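## Structural features

The target is a germacranolide: a ten-membered carbocycle (C1–C10) fused at C6–C7 to a butenolide (O6–C12(=O)–C11=C7) whose C11 carries an acetoxymethyl group (C13). A ketone at C1 is conjugated with an exocyclic methylene at C10 (C14), a trisubstituted cis epoxide spans C4–C5 (methyl C15 on C4), and C8 bears a methacrylate. Three of the four stereocentres are contiguous (C4, C5, C6); the fourth, C8, is separated from C6 by the trigonal C7, so it cannot be relayed from the epoxide. The enone and the methacrylate are Michael acceptors and are labile to ozone, the epoxide and the allylic acetate are acid-sensitive, and C6–H is both the γ-proton of the butenolide and β to the epoxide oxygen, so strong base would open the epoxide. The real difficulties are the medium ring, the tetrasubstituted C7=C11 bond (its geometry decides which C11 substituent can lactonise onto O6), and the control of C8 relative to C4–C6. The feature used is that C1 and C6 face each other across the ring through two five-bond paths (C2–C5 and C10–C7): joining them gives an octalin with ring A (C1–C6, where the epoxide is necessarily cis) and ring B (C1, C6–C10), and the C1 ketone and C6 carbinol are what cleavage of that fusion olefin leaves behind.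

## Logic of the disconnections

27 to 25: the O8–acyl bond is cut and oxygen is put back on C14 across C10=C14. The enone and the methacrylate are the most reactive groups and cannot pass ozone, so they come last. With a free C14 hydroxyl one reagent makes both: both hydroxyls are acylated and the C14 carboxylate, β to the C1 ketone, is eliminated. C10 becomes an sp3 carbon whose configuration is irrelevant. The forward step must use a base mild enough not to deprotonate C6.

25 to 24: two O–Si bonds are cut. Silyl ethers are chosen at both O8 and O14 because an ester at C14 would not survive the dissolving-metal, enolate and hydride steps, and a β-silyloxy ketone is less prone to early elimination than a β-acyloxy ketone. The forward step needs a fluoride source that spares epoxide and acetate.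

24 to 22: the lactone O6–C12 bond and the C6–H bond are cut, so C6 returns to a ketone flanked by the epoxide and a Z enoate. One stereocentre is removed. The forward step must reduce C6 before C1, in the 1,2 sense, and anti to the epoxide oxygen.

22 to 20: C1 and C6 are rejoined as a double bond. Both ketones disappear and the ten-membered ring becomes two six-membered rings. The forward step must cleave C1=C6 and spare C7=C11, which therefore carries the ester, and no ozone-labile group may be present. The olefin geometry is the same in 20 and 22; the descriptor changes from E to Z only because C6 outranks C8 once it is a carbonyl.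

20 to 18: the O8–Si and C8–H bonds are cut. C8 is too far from the epoxide for substrate control, so it is set by reagent-controlled reduction of a ketone; this also erases any earlier configuration at C8. The forward step needs a chiral reductant that tolerates ester, acetate and epoxide.

18 to 14: the acetate is removed, C8 returns to the alcohol level and C13 is raised to a lactone carbonyl bound to O8. A carbonyl tied to O8 must lie cis to C8, so the other carbonyl (C12) is cis to C6; the ring settles the geometry that an intermolecular olefination with a phosphonoacetate could not, and such a reagent would not bring C13 either. The forward steps must distinguish lactone from methyl ester and primary from secondary hydroxyl.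

14 to 11 and 12: the C7=C11 bond and the O8–C13 acyl bond are cut (Knoevenagel retron). This needs an oxygen at C8 of a C7 ketone and only mild base. The C8–H of 14 is acidic and will epimerise; this is harmless because C8 passes through 18.

11 to 10 to 9: the C8–O bond and then the two epoxide C–O bonds are cut. Epoxidation is placed where C1=C6 is an enone olefin and inert to an electrophilic oxidant. No stereocentre is near C4=C5, so the forward step needs a chiral dioxirane; it sets the absolute configuration of the route.

9 to 7: the hydrogens at C2 and C3 are removed and ring A becomes aromatic. Reduction of an aryl ketone at the ipso and para carbons leaves the olefins at C1=C6 and C4=C5 after conjugation; reduction as a plain alkylbenzene would leave C3=C4. The forward step must reduce the ring faster than the carbonyl, and the C14 oxygen must be an ether.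

7 to 4: the O–Si bond is cut, C14 returns to the acid level, and the C6–C7 aryl–acyl bond is cut (Friedel–Crafts retron). Only the remote carboxyl can close a six-membered ring. The forward sequence must reduce an acid beside an aryl ketone.

4 to 1 and 2: the C9–C10 bond is cut (Michael retron). Ring B needs three carbons (C7–C9) between C10 and the arene; a two-carbon haloacetate would give an arylsuccinate and then an indanone, so the acrylate 2 is used. The forward step must stop at mono-addition; C10 is formed racemic on purpose.

## Other disconnections considered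

Alternative 1: The cut is through C6–C7 and the lactone O6–C12 bond. In the forward step the open-chain iodo enoate aldehyde A1 would be treated with CrCl2 and catalytic NiCl2: zerovalent nickel inserts into C7–I, the alkenyl group passes to trivalent chromium and adds to the C6 aldehyde, and the alkoxide lactonises onto the cis ester to give A2.
- In its favour: it is convergent; both rings and C6 arise in one operation; the geometry is defined in an acyclic iodo enoate; C8 and the epoxide can be set on small fragments; organochromium reagents prefer aldehydes over ketones and esters.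
- Against it here: a ten-membered ring must be closed by bond formation under high dilution against transannular strain; C6 depends on the facial bias of an α,β-epoxy aldehyde in a macrocyclic transition state; enone and methacrylate must pass an excess of a one-electron reductant.
- Comparison: the alternative is the better plan for convergence, for C8 and for the steps after the key step (one protecting-group exchange against three steps here). The chosen plan is better for the ring, which is revealed from a bicycle at no entropic cost, and for C6, set by ketone reduction. Mechanistically the two are equal, each resting on one chemoselection. On step count the alternative is probably better if A1 is accessible in about a dozen steps.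

Alternative 2: The cut is the C8–C9 bond with C1–C6 restored. In the forward step the potassium alkoxide of the cyclohexenol A3 (KH, 18-crown-6) would undergo an anionic oxy-Cope shift through a chair, breaking C1–C6 and forming C8–C9, and the C1 enolate would be silylated to A4.
- In its favour: it cleaves the same C1–C6 bond in a concerted, stereospecific event; it creates C8 in the key step, which is better than the oxidation and reduction pair needed here; the C1 oxygen emerges as a regiodefined enol ether toward C10, equal in value to the preinstalled C14 here.
- Against it here: A4 is far from the target. C6 has no oxygen, C12 is a methylene and C4=C5 is still an olefin, so a 1,4-dioxygenation of the C6=C7–C11=C12 diene, oxidation to the lactone and a regio- and face-selective epoxidation in a flexible triene would follow.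
- Comparison: structurally it is better for C8 and worse for the epoxide and C6. The sigmatropic shift is at least as predictable as ozonolysis, but needs strong base. It has fewer steps before the key step and clearly more after it.

Alternative 3: The cut is C7–C8. In the forward step the iodobutenolide aldehyde A5 would be treated with CrCl2 and catalytic NiCl2, and the alkenylchromium at C7 would add to the C8 aldehyde to give the ten-membered alcohol A6.
- In its favour: the butenolide and its geometry are complete before the ring is made, so the geometric problem that costs six steps here does not arise (better than the chosen plan); C4–C6 are set early; the route is convergent.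
- Against it here: medium-ring closure by bond formation; C8 formed under remote control only; the alkenylchromium has the lactone oxygen in the β position, so β-elimination can compete; A6 still needs oxidation at C1, ether-to-acetate exchange at C13 and esterification.
- Comparison: about equal in steps after the key step, better in convergence and geometry, worse in control of C8 and in reliability of ring closure.

Key step: step 14

Remark on the chemistry: locants are those of the germacrane skeleton of the target (C1–C15) throughout; in bicyclic intermediates ring A is C1–C6 and ring B is C1, C6–C10, and a naphthalenone name is added where it helps.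
Remark on the chemistry: C10 is made racemic in step 1 and carried as both epimers (it ends as a trigonal carbon); C8 is uncontrolled in 11 and 13–17 and fixed in step 12; such centres are left open in the SMILES.
Remark on the chemistry: 1, 2 and 12 are taken to be commercial.

## Steps

Step 1
Reactants: 1 methyl 4-methylphenylacetate; 2 methyl acrylate
Product: 4 2-(4-methylphenyl)pentanedioic acid (racemic), via dimethyl 2-(4-methylphenyl)pentanedioate 3 (not isolated)
Conditions: KOt-Bu (0.1 equiv), t-BuOH–THF, 0 °C to rt; then aq. NaOH, MeOH, reflux; HCl
Reagents that add atoms: sodium hydroxide, [Na+].[OH-]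
Why: Base-catalysed Michael addition of the arylacetate enolate to the acrylate forms C9–C10 and supplies C7–C9; the adduct is less acidic than 1, so mono-addition should prevail, and saponification follows in the same flask.

Step 2
Reactants: 4 2-(4-methylphenyl)pentanedioic acid
Product: 5 6-methyl-4-oxo-1,2,3,4-tetrahydronaphthalene-1-carboxylic acid (racemic)
Conditions: P2O5–MeSO3H (1:10 w/w), 50 °C; ice water
Reagents that add atoms: none
Why: Intramolecular Friedel–Crafts acylation; only the remote carboxyl can reach an ortho carbon through a six-membered transition state, and the two ortho positions are equivalent, so one keto acid should form.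

Step 3
Reactants: 5 6-methyl-4-oxo-1,2,3,4-tetrahydronaphthalene-1-carboxylic acid
Product: 6 4-(hydroxymethyl)-7-methyl-3,4-dihydronaphthalen-1(2H)-one (racemic)
Conditions: BH3·SMe2 (1.1 equiv), THF, −10 to 0 °C; MeOH
Reagents that add atoms: none
Why: Chemoselective borane reduction: a carboxylic acid is reduced through its acyloxyborane faster than a conjugated aryl ketone, so one equivalent at low temperature should give the keto alcohol.

Step 4
Reactants: 6 4-(hydroxymethyl)-7-methyl-3,4-dihydronaphthalen-1(2H)-one
Product: 7 4-[(tert-butyldimethylsilyloxy)methyl]-7-methyl-3,4-dihydronaphthalen-1(2H)-one (racemic)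
Conditions: t-BuMe2SiCl, imidazole, DMF, rt
Reagents that add atoms: tert-butyldimethylsilyl chloride, CC(C)(C)[Si](C)(C)Cl
Why: Standard silylation of a primary alcohol; the silyl ether, unlike an ester, should survive the dissolving-metal, enolate and hydride steps and is inert to ozone.

Step 5
Reactants: 7 4-[(tert-butyldimethylsilyloxy)methyl]-7-methyl-3,4-dihydronaphthalen-1(2H)-one
Product: 9 4-[(tert-butyldimethylsilyloxy)methyl]-7-methyl-3,4,5,6-tetrahydronaphthalen-1(2H)-one (racemic; C7 ketone with C6=C1 and C4=C5), via unconjugated dienone 8 (not isolated)
Conditions: K (2.5 equiv), NH3(l)–THF, t-BuOH (1.1 equiv), −78 °C; solid NH4Cl; then 1,8-diazabicyclo[5.4.0]undec-7-ene (DBU, 0.1 equiv), CH2Cl2, 0 °C, argon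
Reagents that add atoms: none
Why: Birch reduction of an aryl ketone in the acceptor sense: the radical anion is protonated para to the acyl-bearing carbon (C3), a second electron gives a cross-conjugated enolate, and protonation at C6 gives 8; the doubly allylic C6–H is then moved to C2 by the amine base, giving the more substituted conjugated C6=C1 and leaving C4=C5 where the epoxide is needed. Low temperature and one equivalent of alcohol should hold the carbonyl as its enolate and prevent further reduction.

Step 6
Reactants: 9 4-[(tert-butyldimethylsilyloxy)methyl]-7-methyl-3,4,5,6-tetrahydronaphthalen-1(2H)-one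
Product: 10 (4S,5R)-4,5-epoxide of 9, i.e. (7S,8R)-4-[(tert-butyldimethylsilyloxy)methyl]-7,8-epoxy-7-methyl-3,4,5,6,7,8-hexahydronaphthalen-1(2H)-one (both C10 epimers)
Conditions: 1,2:4,5-di-O-isopropylidene-β-D-erythro-2,3-hexodiulo-2,6-pyranose (0.3 equiv), KHSO5 (as 2KHSO5·KHSO4·K2SO4), K2CO3, Bu4NHSO4, MeCN–CH2(OMe)2/aq. Na2B4O7 buffer (pH 10.5), 0 °C
Reagents that add atoms: potassium peroxymonosulfate, [K+].[O-]S(=O)(=O)OO
Why: Shi epoxidation: the electrophilic chiral dioxirane should take the trisubstituted C4=C5 bond and leave the enone olefin C6=C1; the spiro transition-state model for a trisubstituted olefin with the D-fructose-derived ketone predicts the (4S,5R) epoxide, independent of the remote C10. This step fixes the absolute configuration of the route.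

Step 7
Reactants: 10 (4S,5R)-epoxy enone
Product: 11 (4S,5R)-8-hydroxy derivative of 10 (α′-hydroxy enone; both C8 and both C10 epimers)
Conditions: KN(SiMe3)2 (1.1 equiv), THF, −78 °C; 3-phenyl-2-(phenylsulfonyl)oxaziridine (1.3 equiv), −78 °C; aq. NH4Cl
Reagents that add atoms: 3-phenyl-2-(phenylsulfonyl)oxaziridine, O=S(=O)(c1ccccc1)N1OC1c1ccccc1
Why: Kinetic deprotonation of the enone with a hindered amide base takes the α′ proton at C8, and the cross-conjugated enolate is hydroxylated by the N-sulfonyloxaziridine (enolate oxidation); the C8 configuration is not controlled and need not be, since C8 later passes through a ketone.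

Step 8
Reactants: 11 (4S,5R)-8-hydroxy epoxy enone; 12 methyl 3-chloro-3-oxopropanoate
Product: 14 butenolide ester (C7=C11 in a lactone ring: carbonyl C13 bound to O8; CO2Me on C11 cis to C6; 4S,5R; C8 and C10 epimers), via malonate ester 13 (not isolated)
Conditions: pyridine, 4-(dimethylamino)pyridine (0.1 equiv), CH2Cl2, 0 °C; then DBU (1.5 equiv), 0 °C to rt, argon
Reagents that add atoms: none
Why: O-Acylation, then intramolecular Knoevenagel condensation (5-exo aldol of the malonate carbon onto the C7 ketone and loss of water) forms the tetrasubstituted C7=C11 bond; the lactone carbonyl tied to O8 must lie cis to C8, so the free ester C12 is cis to C6 without ambiguity. The malonate is far more acidic than any ring proton, so the amidine should not disturb the epoxy enone.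

Step 9
Reactants: 14 butenolide ester
Product: 16 diol methyl ester (C8–OH and C13–OH free; C12 ester cis to C6; 4S,5R), via lactol 15 (not isolated)
Conditions: i-Bu2AlH (1.2 equiv), CH2Cl2, −78 °C; then MeOH, NaBH4, −78 to −20 °C; aq. potassium sodium tartrate
Reagents that add atoms: none
Why: A butenolide carbonyl is more electrophilic than an acyclic methyl ester, so one equivalent of i-Bu2AlH at −78 °C should stop at the aluminium lactolate; after methanolysis the lactol equilibrates with its hydroxy enal, which NaBH4 reduces in the 1,2 sense. C13 thus reaches the alcohol level with the geometry of step 8 retained.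

Step 10
Reactants: 16 diol methyl ester
Product: 17 13-monoacetate of 16 (C8–OH free)
Conditions: Ac2O (1.1 equiv), 2,4,6-collidine, CH2Cl2, −20 °C
Reagents that add atoms: acetic anhydride, CC(=O)OC(C)=O
Why: Selective acylation of the primary allylic alcohol over the hindered secondary one beside the tetrasubstituted olefin, under weakly basic conditions that spare the epoxide.

Step 11
Reactants: 17 13-monoacetate
Product: 18 C8 ketone (13-acetoxy-14-silyloxy-4,5-epoxy-8-oxo dienoate methyl ester; 4S,5R; E; C10 epimers)
Conditions: Dess–Martin periodinane, NaHCO3, CH2Cl2, 0 °C to rt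
Reagents that add atoms: none
Why: Buffered Dess–Martin oxidation of the secondary allylic alcohol; both C8 epimers converge on one ketone, which erases the earlier lack of control.

Step 12
Reactants: 18 C8 ketone
Product: 19 (4S,5R,8R)-8-alcohol
Conditions: (S)-1-methyl-3,3-diphenyltetrahydro-1H,3H-pyrrolo[1,2-c][1,3,2]oxazaborole (0.2 equiv), catecholborane (1.5 equiv), toluene, −78 °C; MeOH, pH 7 buffer
Reagents that add atoms: none
Why: Corey–Bakshi–Shibata reduction: the ketone binds with the tetrasubstituted alkenyl carbon C7 as the large group and the C9 methylene as the small one, so the (S)-catalyst should give the (8R)-alcohol by reagent control, independent of C10 and of the remote epoxide. Catecholborane at −78 °C has little uncatalysed background and leaves ester, acetate and epoxide alone.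

Step 13
Reactants: 19 (4S,5R,8R)-8-alcohol
Product: 20 methyl (4S,5R,8R,E)-13-acetoxy-8,14-bis(tert-butyldimethylsilyloxy)-4,5-epoxy-1,6-cyclogermacra-1(6),7(11)-dien-12-oate (epoxy octalin dienoate; C12 cis to C6)
Conditions: t-BuMe2SiOSO2CF3 (1.3 equiv), 2,6-lutidine, CH2Cl2, −78 °C
Reagents that add atoms: tert-butyldimethylsilyl trifluoromethanesulfonate, CC(C)(C)[Si](C)(C)OS(=O)(=O)C(F)(F)F
Why: Silylation of a hindered secondary alcohol with the silyl triflate and a hindered pyridine at low temperature, conditions that trisubstituted epoxides normally tolerate.

Step 14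
Reactants: 20 epoxy octalin dienoate
Product: 22 methyl (4S,5S,8R,Z)-13-acetoxy-8,14-bis(tert-butyldimethylsilyloxy)-4,5-epoxy-1,6-dioxogermacr-7(11)-en-12-oate (ten-membered 1,6-diketone), via methoxy hydroperoxide 21 (not isolated)
Conditions: O3, CH2Cl2–MeOH (4:1), NaHCO3, Sudan Red 7B, −78 °C; then Me2S, −78 °C to rt
Reagents that add atoms: ozone, [O-][O+]=O
Why: Ozone adds as a 1,3-dipole to the most electron-rich π bond, the tetrasubstituted C1=C6 fusion olefin; the primary ozonide cycloreverts to a C6 ketone and a C1 carbonyl oxide, methanol traps the latter as 21, and Me2S reduces it to the C1 ketone. The closest known reaction is the ozonolysis of 1(6)-octalins to cyclodecane-1,6-diones. The ten-membered ring is not closed by a cyclisation: it is uncovered by scission of the bond shared by rings A and B, so no exo or endo mode and no dilution are involved. No stereocentre is formed or touched; C4, C5 and C8 are carried over and C1 and C6 become trigonal. The selectivity needed is for C1=C6 over C7=C11; it rests on electron density, since C7=C11 carries an ester and an acetoxymethyl group, and on stopping at the indicator end point. Silyl ethers, acetate and epoxide are inert to ozone, and no aryl ether or other olefin is present. Buffered, cold, reductive work-up should keep the diketone from transannular aldol closure.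

Step 15
Reactants: 22 ten-membered 1,6-diketone
Product: 24 (4S,5R,6R,8R)-13-acetoxy-8,14-bis(tert-butyldimethylsilyloxy)-4,5-epoxy-1-oxogermacr-7(11)-en-12,6-olide, via C6 hydroxy ester 23 (not isolated)
Conditions: NaBH4 (0.4 equiv), CeCl3·7H2O (1.2 equiv), MeOH–THF, −78 °C; then 0 °C; pH 7 buffer
Reagents that add atoms: none
Why: Luche reduction: the C6 carbonyl, activated by the epoxide and by the acceptor olefin, should be reduced in the 1,2 sense before the hindered C1 ketone, and hydride is expected to add anti to the epoxide oxygen, the usual outcome for α,β-epoxy ketones, which sets (6R). The C6 alkoxide then closes onto the cis methyl ester (5-exo-trig lactonisation) with loss of methanol.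

Step 16
Reactants: 24 bis-silyl keto lactone
Product: 25 (4S,5R,6R,8R)-13-acetoxy-4,5-epoxy-8,14-dihydroxy-1-oxogermacr-7(11)-en-12,6-olide
Conditions: HF·pyridine, pyridine, THF, 0 °C to rt
Reagents that add atoms: none
Why: Fluoride-mediated cleavage of both silyl ethers under buffered, non-basic conditions, which avoids deprotonation at C6 and retro-aldol loss of C14; the enone is not yet present.

Step 17
Reactants: 25 8,14-diol
Product: 27 (4S,5R,6R,8R)-13-acetoxy-4,5-epoxy-8-(methacryloyloxy)-1-oxogermacra-7(11),10(14)-dien-12,6-olide (CNP0266914.1), via bis-methacrylate 26 (not isolated)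
Conditions: methacrylic anhydride (3 equiv), Et3N, 4-(dimethylamino)pyridine (0.2 equiv), CH2Cl2, 0 °C to rt; then DBU (1.2 equiv), 0 °C
Reagents that add atoms: methacrylic anhydride, C=C(C)C(=O)OC(=O)C(C)=C
Why: Acyl transfer esterifies both hydroxyls; the C14 methacrylate is β to the C1 ketone and is expelled by E1cB elimination to give the C10=C14 methylene, while the C8 ester remains. C10 becomes trigonal here, so both epimers converge on one product.

## Compound list

1 | methyl 4-methylphenylacetate | COC(=O)Cc1ccc(C)cc1 | starting material
2 | methyl acrylate | C=CC(=O)OC | starting material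
3 | dimethyl 2-(4-methylphenyl)pentanedioate (racemic) | COC(=O)CCC(C(=O)OC)c1ccc(C)cc1 | intermediate (not isolated)
4 | 2-(4-methylphenyl)pentanedioic acid (racemic) | OC(=O)CCC(C(=O)O)c1ccc(C)cc1 | intermediate
5 | 6-methyl-4-oxo-1,2,3,4-tetrahydronaphthalene-1-carboxylic acid (racemic) | O=C1CCC(C(=O)O)c2ccc(C)cc12 | intermediate
6 | 4-(hydroxymethyl)-7-methyl-3,4-dihydronaphthalen-1(2H)-one (racemic) | O=C1CCC(CO)c2ccc(C)cc12 | intermediate
7 | 4-[(tert-butyldimethylsilyloxy)methyl]-7-methyl-3,4-dihydronaphthalen-1(2H)-one (racemic) | O=C1CCC(CO[Si](C)(C)C(C)(C)C)c2ccc(C)cc12 | intermediate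
8 | 4-[(tert-butyldimethylsilyloxy)methyl]-7-methyl-3,4,6,8a-tetrahydronaphthalen-1(2H)-one (unconjugated dienone, diastereomers) | O=C1CCC(CO[Si](C)(C)C(C)(C)C)C2=CCC(C)=CC12 | intermediate (not isolated)
9 | 4-[(tert-butyldimethylsilyloxy)methyl]-7-methyl-3,4,5,6-tetrahydronaphthalen-1(2H)-one (racemic) | O=C1CCC(CO[Si](C)(C)C(C)(C)C)C3=C1C=C(C)CC3 | intermediate
10 | (4S,5R)-epoxy enone [(7S,8R)-4-[(tert-butyldimethylsilyloxy)methyl]-7,8-epoxy-7-methyl-3,4,5,6,7,8-hexahydronaphthalen-1(2H)-one], both C10 epimers | O=C1CCC(CO[Si](C)(C)C(C)(C)C)C3=C1[C@H]2O[C@@]2(C)CC3 | intermediate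
11 | (4S,5R)-8-hydroxy epoxy enone, C8 and C10 epimers | O=C1C(O)CC(CO[Si](C)(C)C(C)(C)C)C3=C1[C@H]2O[C@@]2(C)CC3 | intermediate
12 | methyl 3-chloro-3-oxopropanoate | COC(=O)CC(Cl)=O | starting material
13 | 8-O-(methoxycarbonylacetyl) ester of 11 | O=C1C(OC(=O)CC(=O)OC)CC(CO[Si](C)(C)C(C)(C)C)C3=C1[C@H]2O[C@@]2(C)CC3 | intermediate (not isolated)
14 | (4S,5R)-butenolide ester: C7=C11, C13 lactone on O8, CO2Me (C12) cis to C6; C8 and C10 epimers | COC(=O)C1=C2C(OC1=O)CC(CO[Si](C)(C)C(C)(C)C)C3=C2[C@H]4O[C@@]4(C)CC3 | intermediate
15 | lactol of 14 (C13 hemiacetal) | COC(=O)C1=C2C(OC1O)CC(CO[Si](C)(C)C(C)(C)C)C3=C2[C@H]4O[C@@]4(C)CC3 | intermediate (not isolated)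
16 | (4S,5R)-8,13-diol methyl ester (C12 cis to C6), C8 and C10 epimers | COC(=O)/C(CO)=C1/C(O)CC(CO[Si](C)(C)C(C)(C)C)C3=C1[C@H]2O[C@@]2(C)CC3 | intermediate
17 | 13-monoacetate of 16 | COC(=O)/C(COC(C)=O)=C1/C(O)CC(CO[Si](C)(C)C(C)(C)C)C3=C1[C@H]2O[C@@]2(C)CC3 | intermediate
18 | (4S,5R)-8-ketone, C10 epimers | COC(=O)/C(COC(C)=O)=C1/C(=O)CC(CO[Si](C)(C)C(C)(C)C)C3=C1[C@H]2O[C@@]2(C)CC3 | intermediate
19 | (4S,5R,8R)-8-alcohol, C10 epimers | COC(=O)/C(COC(C)=O)=C1/[C@H](O)CC(CO[Si](C)(C)C(C)(C)C)C3=C1[C@H]2O[C@@]2(C)CC3 | intermediate
20 | methyl (4S,5R,8R,E)-13-acetoxy-8,14-bis(tert-butyldimethylsilyloxy)-4,5-epoxy-1,6-cyclogermacra-1(6),7(11)-dien-12-oate, C10 epimers | COC(=O)/C(COC(C)=O)=C1/[C@H](O[Si](C)(C)C(C)(C)C)CC(CO[Si](C)(C)C(C)(C)C)C3=C1[C@H]2O[C@@]2(C)CC3 | intermediate (precursor of the key step)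
21 | C1 methoxy hydroperoxide, C6 ketone | COC(=O)/C(COC(C)=O)=C1/[C@H](O[Si](C)(C)C(C)(C)C)CC(CO[Si](C)(C)C(C)(C)C)C(OC)(OO)CC[C@]2(C)O[C@@H]2C1=O | intermediate (not isolated)
22 | methyl (4S,5S,8R,Z)-13-acetoxy-8,14-bis(tert-butyldimethylsilyloxy)-4,5-epoxy-1,6-dioxogermacr-7(11)-en-12-oate, C10 epimers | COC(=O)/C(COC(C)=O)=C1/[C@H](O[Si](C)(C)C(C)(C)C)CC(CO[Si](C)(C)C(C)(C)C)C(=O)CC[C@]2(C)O[C@@H]2C1=O | intermediate (product of the key step)
23 | (6R)-6-hydroxy ester from 22 | COC(=O)/C(COC(C)=O)=C1/[C@H](O[Si](C)(C)C(C)(C)C)CC(CO[Si](C)(C)C(C)(C)C)C(=O)CC[C@]2(C)O[C@@H]2[C@@H]1O | intermediate (not isolated)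
24 | (4S,5R,6R,8R)-13-acetoxy-8,14-bis(tert-butyldimethylsilyloxy)-4,5-epoxy-1-oxogermacr-7(11)-en-12,6-olide, C10 epimers | CC(C)(C)[Si](C)(C)O[C@@H]1CC(CO[Si](C)(C)C(C)(C)C)C(=O)CC[C@]2(C)O[C@@H]2[C@@H]2OC(=O)C(COC(C)=O)=C21 | intermediate
25 | (4S,5R,6R,8R)-13-acetoxy-4,5-epoxy-8,14-dihydroxy-1-oxogermacr-7(11)-en-12,6-olide, C10 epimers | O[C@@H]1CC(CO)C(=O)CC[C@]2(C)O[C@@H]2[C@@H]2OC(=O)C(COC(C)=O)=C21 | intermediate
26 | 8,14-bis-methacrylate of 25 | C=C(C)C(=O)O[C@@H]1CC(COC(=O)C(C)=C)C(=O)CC[C@]2(C)O[C@@H]2[C@@H]2OC(=O)C(COC(C)=O)=C21 | intermediate (not isolated)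
27 | (4S,5R,6R,8R)-13-acetoxy-4,5-epoxy-8-(methacryloyloxy)-1-oxogermacra-7(11),10(14)-dien-12,6-olide | C=C(C)C(=O)O[C@@H]1CC(=C)C(=O)CC[C@]2(C)O[C@@H]2[C@@H]2OC(=O)C(COC(C)=O)=C21 | target

Total step count: 17. Longest linear sequence: 17 steps (1 to 27); the route is linear.

## Least certain steps

Step 14 (key step). The most likely failures are over-oxidation, by attack on C7=C11 or by anomalous fragmentation of the carbonyl oxide next to the epoxide, and transannular aldol closure of the new diketone during work-up. Fallback: from 20, stoichiometric OsO4 with N,N,N′,N′-tetramethylethylenediamine in CH2Cl2 at −78 °C should dihydroxylate the more electron-rich fusion olefin; after NaHSO3 cleavage of the osmate ester this gives the cis-1,6-diol F1, and Pb(OAc)4 in CH2Cl2 at 0 °C cleaves the glycol and rejoins the route at 22.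

Step 5. The carbonyl may be reduced instead of the ring (ketyl protonation, then benzylic C–O hydrogenolysis), or the dienone may be reduced further. Fallback: from 7, the carbonyl is first masked as its potassium enolate with KN(SiMe3)2 and the ring is then reduced with Li in NH3 and t-BuOH as an alkylbenzene, which after protonation gives the skipped dienone F2 (C6=C1 enone, isolated C3=C4). Migration of C3=C4 into conjugation with catalytic RhCl3·3H2O in EtOH rejoins the route at 9.

Step 9. The hydride may fail to distinguish lactone from methyl ester, or may be consumed by deprotonation of the acidic C8–H so that 14 is returned. Fallback: from 11, heating with 2,2-dimethyl-1,3-dioxane-4,6-dione (Meldrum's acid) in toluene gives the malonic half ester F3, and DBU closes it to the butenolide carboxylic acid F4. As a carboxylate C12 is inert to hydride, so LiBH4 in THF reduces only the lactone to the diol acid F5, and Me3SiCHN2 in MeOH–toluene methylates it and rejoins the route at 16.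

Step 15. Reduction of the C1 ketone may compete, and facial selectivity at C6 in the flexible ring may be poorer than in acyclic epoxy ketones. Fallback: from 22, both ketones are reduced with excess NaBH4 and CeCl3, the C6 alcohol lactonises to the 1-hydroxy lactone F6, and buffered Dess–Martin oxidation of the remaining C1 carbinol rejoins the route at 24.

Step 17. Base may open the epoxide through deprotonation at C6, or add to the new enone, during the one-pot acylation and elimination. Fallback: from 25, selective sulfonylation of the primary hydroxyl with MeSO2Cl and 2,4,6-collidine at −30 °C gives the 14-methanesulfonate F7, which eliminates with Et3N at −20 °C to the 8-hydroxy enone F8. Esterification with methacrylic acid, N,N′-diisopropylcarbodiimide and catalytic 4-(dimethylamino)pyridine then gives 27.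

## Further compounds

F1 | step 14 | cis-1,6-diol of 20 | COC(=O)/C(COC(C)=O)=C1/[C@H](O[Si](C)(C)C(C)(C)C)CC(CO[Si](C)(C)C(C)(C)C)C3(O)C1(O)[C@H]2O[C@@]2(C)CC3
F2 | step 5 | 4-[(tert-butyldimethylsilyloxy)methyl]-7-methyl-3,4,5,8-tetrahydronaphthalen-1(2H)-one | O=C1CCC(CO[Si](C)(C)C(C)(C)C)C3=C1CC(C)=CC3
F3 | step 9 | malonic half ester of 11 | O=C1C(OC(=O)CC(=O)O)CC(CO[Si](C)(C)C(C)(C)C)C3=C1[C@H]2O[C@@]2(C)CC3
F4 | step 9 | butenolide carboxylic acid (C12 acid analogue of 14) | OC(=O)C1=C2C(OC1=O)CC(CO[Si](C)(C)C(C)(C)C)C3=C2[C@H]4O[C@@]4(C)CC3
F5 | step 9 | diol acid (C12 acid analogue of 16) | OC(=O)/C(CO)=C1/C(O)CC(CO[Si](C)(C)C(C)(C)C)C3=C1[C@H]2O[C@@]2(C)CC3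
F6 | step 15 | 1-hydroxy lactone (C1 carbinol analogue of 24) | CC(C)(C)[Si](C)(C)O[C@@H]1CC(CO[Si](C)(C)C(C)(C)C)C(O)CC[C@]2(C)O[C@@H]2[C@@H]2OC(=O)C(COC(C)=O)=C21
F7 | step 17 | 14-methanesulfonate of 25 | O[C@@H]1CC(COS(C)(=O)=O)C(=O)CC[C@]2(C)O[C@@H]2[C@@H]2OC(=O)C(COC(C)=O)=C21
F8 | step 17 | 8-hydroxy enone (8-O-deacyl target) | O[C@@H]1CC(=C)C(=O)CC[C@]2(C)O[C@@H]2[C@@H]2OC(=O)C(COC(C)=O)=C21
A1 | alternative 1 | open-chain Z iodo enoate with C6 epoxy aldehyde | C=C(C)C(=O)O[C@@H](/C(I)=C(\CO[Si](C)(C)C(C)(C)C)C(=O)OC)CC(=C)C(=O)CC[C@]1(C)O[C@@H]1C=O
A2 | alternative 1 | target skeleton with C13 silyl ether | C=C(C)C(=O)O[C@@H]1CC(=C)C(=O)CC[C@]2(C)O[C@@H]2[C@@H]2OC(=O)C(CO[Si](C)(C)C(C)(C)C)=C21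
A3 | alternative 2 | 1-vinyl-6-dienyl cyclohex-4-en-1-ol (configuration drawn for a chair transition state) | C=C[C@@]1(O)CCC(C)=C[C@@H]1/C(=C/OCc1ccc(OC)cc1)C(=C)CO[Si](C)(C)C(C)(C)C
A4 | alternative 2 | ten-membered C1 silyl enol ether with C8 PMB ether | C[Si](C)(C)O/C1=C\C[C@@H](OCc2ccc(OC)cc2)/C(C(=C)CO[Si](C)(C)C(C)(C)C)=C/C=C(C)\CC1
A5 | alternative 3 | β-iodobutenolide with tethered C8 aldehyde | O=CCC(=C)[C@@H](O[Si](C)(C)C(C)(C)C)CC[C@]1(C)O[C@@H]1[C@@H]1OC(=O)C(COCc2ccc(OC)cc2)=C1I
A6 | alternative 3 | ten-membered C8 alcohol | O[C@@H]1CC(=C)[C@@H](O[Si](C)(C)C(C)(C)C)CC[C@]2(C)O[C@@H]2[C@@H]2OC(=O)C(COCc3ccc(OC)cc3)=C21
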